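The target is divided at the bridging CH2 into an (R)-acyl trione and a cyclopentane hydroxy aldehyde, united last by reductive alkylation. The plan rests on the cyclopentane ring. Its two adjacent unsubstituted methylenes, C3 and C4, flanked by carbinol carbon C2 and isopropenyl-bearing C5, are made as the C=C bond of a cyclopentenone whose carbonyl is the future C2. One ring-closing metathesis forms that bond, closes the five-membered ring and leaves an enone alkene that hydride removes without touching the isopropenyl group. Its precursor is an acyclic (4R,5R)-hepta-1,6-dien-3-one, a vinyl ketone carrying silyloxymethyl, vinyl and isopropenyl groups, with both stereocentres fixed beforehand.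

Key step: step 11

Assumption: the (Sa,S,S) ligand is taken to give the (R)-malonate in step 4 (its mirror image is equally available if the sense proves opposite), and the enantiomer collected in step 18 is identified as (R) by comparing measured and calculated circular dichroism.

Step 1
Reactants: 1 methacrolein (2-methylprop-2-enal); 2 triethyl phosphonoacetate
Product: 3 ethyl (2E)-4-methylpenta-2,4-dienoate
Conditions: NaH, THF, 0 °C to rt
Reagents that add atoms: none
Why: Horner-Wadsworth-Emmons olefination of an enal with a stabilised phosphonate anion is reliably E-selective and leaves the 1,1-disubstituted alkene untouched.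

Step 2
Reactants: 3 ethyl (2E)-4-methylpenta-2,4-dienoate
Product: 4 (2E)-4-methylpenta-2,4-dien-1-ol
Conditions: i-Bu2AlH (2.2 equiv), CH2Cl2, -78 °C; aq potassium sodium tartrate
Reagents that add atoms: none
Why: Low-temperature i-Bu2AlH reduction of a conjugated ester is a 1,2-process that ends at the allylic alcohol and keeps the diene and its E geometry.

Step 3
Reactants: 4 (2E)-4-methylpenta-2,4-dien-1-ol
Product: 5 methyl (2E)-4-methylpenta-2,4-dien-1-yl carbonate
Conditions: ClCO2Me, pyridine, CH2Cl2, 0 °C
Reagents that add atoms: methyl chloroformate, COC(=O)Cl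
Why: Simple O-acylation with a chloroformate gives the allylic carbonate, a leaving group that ionises on iridium and liberates methoxide as its own base.

Step 4
Reactants: 5 methyl (2E)-4-methylpenta-2,4-dien-1-yl carbonate; 6 dimethyl malonate
Product: 7 dimethyl 2-[(3R)-2-methylpenta-1,4-dien-3-yl]propanedioate
Conditions: [Ir(cod)Cl]2 (2 mol%), (Sa,S,S)-BINOL N,N-bis(1-phenylethyl)phosphoramidite (4 mol%), 1,5,7-triazabicyclo[4.4.0]dec-5-ene (8 mol%), THF, rt
Reagents that add atoms: none
Why: Iridium-catalysed asymmetric allylic alkylation, known for dienyl carbonates, delivers the malonate to the substituted allyl terminus, and the cyclometallated phosphoramidite complex dictates the face of attack, which sets the (R) centre that becomes ring carbon C5 of the target.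

Step 5
Reactants: 7 dimethyl 2-[(3R)-2-methylpenta-1,4-dien-3-yl]propanedioate
Product: 9 (3S)-3-ethenyl-4-methylpent-4-enoic acid, via malonic diacid 8 (not isolated)
Conditions: KOH, MeOH/H2O, 60 °C; 1 M HCl to pH 2, 0 °C, extraction; pyridine, 110 °C
Reagents that add atoms: potassium hydroxide, [K+].[OH-]
Why: Malonic ester saponification and thermal decarboxylation remove the surplus carboxyl group, loss of CO2 in pyridine keeps the medium basic so that the acid does not lactonise onto the isopropenyl group, and the doubly allylic C-H is far too weakly acidic to be disturbed (the descriptor changes only through ligand ranking).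

Step 6
Reactants: 9 (3S)-3-ethenyl-4-methylpent-4-enoic acid; 10 (4S)-4-benzyl-1,3-oxazolidin-2-one
Product: 12 (4S)-4-benzyl-3-[(3S)-3-ethenyl-4-methylpent-4-enoyl]-1,3-oxazolidin-2-one, via mixed pivalic anhydride 11 (not isolated)
Conditions: t-BuCOCl, Et3N, THF, -20 °C; then LiCl, 10, -20 °C to rt
Reagents that add atoms: none
Why: N-Acylation of the oxazolidinone through a mixed pivalic anhydride with LiCl activation is a standard mild way to attach the auxiliary, attack occurring at the less hindered carbonyl group.

Step 7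
Reactants: 12 (4S)-4-benzyl-3-[(3S)-3-ethenyl-4-methylpent-4-enoyl]-1,3-oxazolidin-2-one
Product: 14 (4S)-4-benzyl-3-[(2R,3R)-3-ethenyl-2-(hydroxymethyl)-4-methylpent-4-enoyl]-1,3-oxazolidin-2-one, via chlorotitanium Z-enolate 13 (not isolated)
Conditions: TiCl4 (1.05 equiv), i-Pr2NEt (1.1 equiv), CH2Cl2, 0 °C; 1,3,5-trioxane (1.2 equiv), TiCl4 (1.05 equiv), 0 °C; aq NH4Cl
Reagents that add atoms: 1,3,5-trioxane, C1OCOCO1
Why: In this auxiliary-controlled hydroxymethylation (titanium enolate addition to activated trioxane) the chelated Z-enolate is attacked on the face away from the benzyl group, which sets the (2R) centre, the future ring carbon C1, independently of its neighbour, and with only a slight excess of electrophile the enolate should outrun the isopropenyl group.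

Step 8
Reactants: 14 (4S)-4-benzyl-3-[(2R,3R)-3-ethenyl-2-(hydroxymethyl)-4-methylpent-4-enoyl]-1,3-oxazolidin-2-one
Product: 15 (2R,3R)-3-ethenyl-2-(hydroxymethyl)-N-methoxy-N,4-dimethylpent-4-enamide
Conditions: MeNH(OMe)·HCl (3 equiv), AlMe3 (3 equiv), CH2Cl2, -10 °C to rt; aq potassium sodium tartrate
Reagents that add atoms: N,O-dimethylhydroxylamine hydrochloride, CNOC.Cl
Why: Aluminium amide transamination of a beta-hydroxy imide, assisted by the free hydroxyl group, cleaves the exocyclic acyl bond without epimerisation and returns the auxiliary.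

Step 9
Reactants: 15 (2R,3R)-3-ethenyl-2-(hydroxymethyl)-N-methoxy-N,4-dimethylpent-4-enamide
Product: 16 (2R,3R)-2-{[tert-butyl(dimethyl)silyl]oxymethyl}-3-ethenyl-N-methoxy-N,4-dimethylpent-4-enamide
Conditions: TBSCl, imidazole, CH2Cl2, rt
Reagents that add atoms: tert-butyldimethylsilyl chloride, CC(C)(C)[Si](C)(C)Cl
Why: Standard silylation of a primary alcohol gives an ether that is inert to Grignard reagents, ruthenium carbenes, copper hydride and organocerium reagents.

Step 10
Reactants: 16 (2R,3R)-2-{[tert-butyl(dimethyl)silyl]oxymethyl}-3-ethenyl-N-methoxy-N,4-dimethylpent-4-enamide; 17 vinylmagnesium bromide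
Product: 19 (4R,5R)-4-{[tert-butyl(dimethyl)silyl]oxymethyl}-5-(prop-1-en-2-yl)hepta-1,6-dien-3-one, via magnesium hemiaminal chelate 18 (not isolated)
Conditions: 17 (2 equiv), THF, -78 to 0 °C; inverse quench into cold 1 M HCl
Reagents that add atoms: none
Why: In the Weinreb ketone synthesis the chelated adduct persists until the quench, so that over-addition and enolisation of the ketone are avoided, and pouring into cold acid protonates the released amine before it can add to the vinyl ketone.

Step 11
Reactants: 19 (4R,5R)-4-{[tert-butyl(dimethyl)silyl]oxymethyl}-5-(prop-1-en-2-yl)hepta-1,6-dien-3-one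
Product: 20 (4R,5R)-5-{[tert-butyl(dimethyl)silyl]oxymethyl}-4-(prop-1-en-2-yl)cyclopent-2-en-1-one (trans)
Conditions: second-generation Grubbs catalyst RuCl2(=CHPh)(PCy3)(SIMes) (5 mol%), 1,4-benzoquinone (10 mol%), CH2Cl2 (0.005 M), 40 °C, argon sparge
Reagents that add atoms: none
Why: The ruthenium benzylidene exchanges first with the monosubstituted C6=C7 vinyl group, the new alkylidene adds across the C1=C2 alkene of the vinyl ketone in an intramolecular [2+2] step, and cycloreversion of the ruthenacyclobutane releases the enone and a methylidene that carries the chain with loss of ethene. The closest known reaction type is ring-closing metathesis of hepta-1,6-dien-3-ones to 4-substituted cyclopent-2-enones. The single ring is a five-membered carbocycle closed by joining chain carbons C2 and C6, which become C2 and C3 of the enone and later the two ring methylenes. No stereocentre is formed, and the neutral medium leaves the (4R,5R) pair from steps 4 and 7 untouched, so the trans enone arises without base treatment of a product whose C4-H is both vinylogously acidic and allylic. Chemoselectivity among three alkenes is needed: the isopropenyl group is 1,1-disubstituted and slow to load, from the C6 alkylidene it could only give a three-membered ring, and closure of the enone onto it would need the disfavoured acyl-substituted carbene and a trisubstituted alkene. High dilution counters oligomerisation of the vinyl ketone, and 1,4-benzoquinone intercepts ruthenium hydrides that would move the alkenes into conjugation.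

Step 12
Reactants: 20 (4R,5R)-5-{[tert-butyl(dimethyl)silyl]oxymethyl}-4-(prop-1-en-2-yl)cyclopent-2-en-1-one
Product: 21 (2R,3R)-2-{[tert-butyl(dimethyl)silyl]oxymethyl}-3-(prop-1-en-2-yl)cyclopentan-1-one
Conditions: [(Ph3P)CuH]6 (0.4 equiv), H2O (5 equiv), degassed toluene, rt
Reagents that add atoms: none
Why: Copper hydride conjugate reduction delivers hydride only to the beta-carbon of the electron-poor enone, so the isopropenyl group survives and the stereocentre on the other side of the carbonyl group is not involved.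

Step 13
Reactants: 21 (2R,3R)-2-{[tert-butyl(dimethyl)silyl]oxymethyl}-3-(prop-1-en-2-yl)cyclopentan-1-one
Product: 22 (1R,2R,3R)-2-{[tert-butyl(dimethyl)silyl]oxymethyl}-1-methyl-3-(prop-1-en-2-yl)cyclopentan-1-ol
Conditions: anhydrous CeCl3 (2 equiv), MeMgBr (2 equiv), THF, -78 °C; then 21, -78 °C; sat. aq NH4Cl
Reagents that add atoms: methylmagnesium bromide, C[Mg]Br
Why: 1,2-Addition of the weakly basic organocerium reagent avoids enolisation and loss of silanolate, and the nucleophile should approach anti to the adjacent silyloxymethyl arm, as bulky nucleophiles do with trans-2,3-disubstituted cyclopentanones, which sets the (1R) carbinol centre with OH cis to that arm.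

Step 14
Reactants: 22 (1R,2R,3R)-2-{[tert-butyl(dimethyl)silyl]oxymethyl}-1-methyl-3-(prop-1-en-2-yl)cyclopentan-1-ol
Product: 23 (1R,2R,3R)-2-(hydroxymethyl)-1-methyl-3-(prop-1-en-2-yl)cyclopentan-1-ol
Conditions: Bu4NF, THF, rt
Reagents that add atoms: none
Why: Fluoride-induced desilylation acts on the Si-O bond alone and leaves the tertiary alcohol and the alkene untouched.

Step 15
Reactants: 23 (1R,2R,3R)-2-(hydroxymethyl)-1-methyl-3-(prop-1-en-2-yl)cyclopentan-1-ol
Product: 24 (1S,2R,5R)-2-hydroxy-2-methyl-5-(prop-1-en-2-yl)cyclopentane-1-carbaldehyde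
Conditions: TEMPO (10 mol%), PhI(OAc)2 (1.1 equiv), CH2Cl2, rt; used at once
Reagents that add atoms: none
Why: Oxoammonium (TEMPO) oxidation acts on the primary alcohol only, stops at the aldehyde and runs under nearly neutral conditions that spare the beta-hydroxy aldehyde.

Step 16
Reactants: 25 2-methylbenzene-1,3,5-triol (2-methylphloroglucinol); 26 2-methylpropanoyl chloride
Product: 27 2-methyl-1-(2,4,6-trihydroxy-3-methylphenyl)propan-1-one
Conditions: AlCl3 (4 equiv), CH2Cl2/MeNO2, 0 to 40 °C; cold aq HCl
Reagents that add atoms: none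
Why: Friedel-Crafts C-acylation of the electron-rich triol gives one product because both free ring positions are equivalent and the aryl ketone formed is deactivated towards a second acylation.

Step 17
Reactants: 27 2-methyl-1-(2,4,6-trihydroxy-3-methylphenyl)propan-1-one; 28 1-bromo-3-methylbut-2-ene (prenyl bromide)
Product: 29 rac-3,5-dihydroxy-6-methyl-6-(3-methylbut-2-en-1-yl)-2-(2-methylpropanoyl)cyclohexa-2,4-dien-1-one
Conditions: NaOMe (2.1 equiv), MeOH, 0 °C; 28 (1.0 equiv), 0 °C to rt; 1 M HCl; partition with aq NaHCO3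
Reagents that add atoms: none
Why: In this alkylative dearomatisation of an acylphloroglucinol the protic medium steers the phenolate to C-alkylation, the methyl-bearing ring carbon is the most electron-rich site, so prenylation there creates the quaternary carbon as a racemate, and the far more acidic trione is parted from any ring-prenylated arene by bicarbonate extraction.

Step 18
Reactants: 29 rac-3,5-dihydroxy-6-methyl-6-(3-methylbut-2-en-1-yl)-2-(2-methylpropanoyl)cyclohexa-2,4-dien-1-one
Product: 30 (6R)-3,5-dihydroxy-6-methyl-6-(3-methylbut-2-en-1-yl)-2-(2-methylpropanoyl)cyclohexa-2,4-dien-1-one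
Conditions: preparative HPLC, amylose tris(3,5-dimethylphenylcarbamate) on silica, heptane/i-PrOH/CF3CO2H
Reagents that add atoms: none
Why: Chromatographic resolution on a chiral stationary phase, routine for enolised triones of this class, supplies the (R)-enantiomer, whose quaternary carbon carries no hydrogen and therefore cannot epimerise later.

Step 19
Reactants: 24 (1S,2R,5R)-2-hydroxy-2-methyl-5-(prop-1-en-2-yl)cyclopentane-1-carbaldehyde; 30 (6R)-3,5-dihydroxy-6-methyl-6-(3-methylbut-2-en-1-yl)-2-(2-methylpropanoyl)cyclohexa-2,4-dien-1-one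
Product: 32 (6R)-3,5-dihydroxy-4-{[(1S,2R,5R)-2-hydroxy-2-methyl-5-(prop-1-en-2-yl)cyclopentyl]methyl}-6-methyl-6-(3-methylbut-2-en-1-yl)-2-(2-methylpropanoyl)cyclohexa-2,4-dien-1-one, via alkylidene trione 31 (not isolated)
Conditions: diethyl 2,6-dimethyl-1,4-dihydropyridine-3,5-dicarboxylate (Hantzsch ester, 1.2 equiv), L-proline (20 mol%), CH2Cl2, rt
Reagents that add atoms: none
Why: In this organocatalytic three-component reductive alkylation (Knoevenagel condensation, then Hantzsch ester transfer hydrogenation) the only free ring CH of 30 condenses with the aldehyde and the electron-poor alkylidene takes up hydride, no stereocentre is formed, the aldehyde-bearing carbon already sits trans to both neighbouring carbon substituents, and the trans isopropenyl group cannot reach the alkylidene without a strained trans-fused bicycle.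

Compound list
1 | methacrolein | C=C(C)C=O | starting material
2 | triethyl phosphonoacetate | CCOC(=O)CP(=O)(OCC)OCC | starting material
3 | ethyl (2E)-4-methylpenta-2,4-dienoate | CCOC(=O)/C=C/C(C)=C | intermediate
4 | (2E)-4-methylpenta-2,4-dien-1-ol | OC/C=C/C(C)=C | intermediate
5 | methyl (2E)-4-methylpenta-2,4-dien-1-yl carbonate | COC(=O)OC/C=C/C(C)=C | intermediate
6 | dimethyl malonate | COC(=O)CC(=O)OC | starting material
7 | dimethyl 2-[(3R)-2-methylpenta-1,4-dien-3-yl]propanedioate | COC(=O)C(C(=O)OC)[C@@H](C=C)C(C)=C | intermediate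
8 | 2-[(3R)-2-methylpenta-1,4-dien-3-yl]propanedioic acid | OC(=O)C(C(=O)O)[C@@H](C=C)C(C)=C | intermediate
9 | (3S)-3-ethenyl-4-methylpent-4-enoic acid | OC(=O)C[C@@H](C=C)C(C)=C | intermediate
10 | (4S)-4-benzyl-1,3-oxazolidin-2-one | O=C1N[C@@H](Cc2ccccc2)CO1 | starting material
11 | (3S)-3-ethenyl-4-methylpent-4-enoic 2,2-dimethylpropanoic anhydride | CC(C)(C)C(=O)OC(=O)C[C@@H](C=C)C(C)=C | intermediate
12 | (4S)-4-benzyl-3-[(3S)-3-ethenyl-4-methylpent-4-enoyl]-1,3-oxazolidin-2-one | O=C(C[C@@H](C=C)C(C)=C)N1[C@@H](Cc2ccccc2)COC1=O | intermediate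
13 | trichlorotitanium (Z)-enolate of 12 | C=C(C)[C@H](C=C)/C=C(\O[Ti](Cl)(Cl)Cl)N1[C@@H](Cc2ccccc2)COC1=O | intermediate
14 | (4S)-4-benzyl-3-[(2R,3R)-3-ethenyl-2-(hydroxymethyl)-4-methylpent-4-enoyl]-1,3-oxazolidin-2-one | O=C([C@@H](CO)[C@@H](C=C)C(C)=C)N1[C@@H](Cc2ccccc2)COC1=O | intermediate
15 | (2R,3R)-3-ethenyl-2-(hydroxymethyl)-N-methoxy-N,4-dimethylpent-4-enamide | CON(C)C(=O)[C@@H](CO)[C@@H](C=C)C(C)=C | intermediate
16 | (2R,3R)-2-{[tert-butyl(dimethyl)silyl]oxymethyl}-3-ethenyl-N-methoxy-N,4-dimethylpent-4-enamide | CON(C)C(=O)[C@@H](CO[Si](C)(C)C(C)(C)C)[C@@H](C=C)C(C)=C | intermediate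
17 | vinylmagnesium bromide | C=C[Mg]Br | starting material
18 | bromomagnesium hemiaminal chelate from 16 and 17 | C=CC(O[Mg]Br)(N(C)OC)[C@@H](CO[Si](C)(C)C(C)(C)C)[C@@H](C=C)C(C)=C | intermediate
19 | (4R,5R)-4-{[tert-butyl(dimethyl)silyl]oxymethyl}-5-(prop-1-en-2-yl)hepta-1,6-dien-3-one | C=CC(=O)[C@@H](CO[Si](C)(C)C(C)(C)C)[C@@H](C=C)C(C)=C | intermediate
20 | (4R,5R)-5-{[tert-butyl(dimethyl)silyl]oxymethyl}-4-(prop-1-en-2-yl)cyclopent-2-en-1-one | C=C(C)[C@@H]1C=CC(=O)[C@H]1CO[Si](C)(C)C(C)(C)C | intermediate
21 | (2R,3R)-2-{[tert-butyl(dimethyl)silyl]oxymethyl}-3-(prop-1-en-2-yl)cyclopentan-1-one | C=C(C)[C@@H]1CCC(=O)[C@H]1CO[Si](C)(C)C(C)(C)C | intermediate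
22 | (1R,2R,3R)-2-{[tert-butyl(dimethyl)silyl]oxymethyl}-1-methyl-3-(prop-1-en-2-yl)cyclopentan-1-ol | C=C(C)[C@@H]1CC[C@@](C)(O)[C@H]1CO[Si](C)(C)C(C)(C)C | intermediate
23 | (1R,2R,3R)-2-(hydroxymethyl)-1-methyl-3-(prop-1-en-2-yl)cyclopentan-1-ol | C=C(C)[C@@H]1CC[C@@](C)(O)[C@H]1CO | intermediate
24 | (1S,2R,5R)-2-hydroxy-2-methyl-5-(prop-1-en-2-yl)cyclopentane-1-carbaldehyde | C=C(C)[C@@H]1CC[C@@](C)(O)[C@H]1C=O | intermediate
25 | 2-methylbenzene-1,3,5-triol | Cc1c(O)cc(O)cc1O | starting material
26 | 2-methylpropanoyl chloride | CC(C)C(=O)Cl | starting material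
27 | 2-methyl-1-(2,4,6-trihydroxy-3-methylphenyl)propan-1-one | CC(C)C(=O)c1c(O)cc(O)c(C)c1O | intermediate
28 | 1-bromo-3-methylbut-2-ene | CC(C)=CCBr | starting material
29 | rac-3,5-dihydroxy-6-methyl-6-(3-methylbut-2-en-1-yl)-2-(2-methylpropanoyl)cyclohexa-2,4-dien-1-one | CC(C)C(=O)C1=C(O)C=C(O)C(C)(CC=C(C)C)C1=O | intermediate
30 | (6R)-3,5-dihydroxy-6-methyl-6-(3-methylbut-2-en-1-yl)-2-(2-methylpropanoyl)cyclohexa-2,4-dien-1-one | CC(C)C(=O)C1=C(O)C=C(O)[C@@](C)(CC=C(C)C)C1=O | intermediate
31 | alkylidene trione from 24 and 30 (alkene geometry open) | C=C(C)[C@@H]1CC[C@@](C)(O)[C@H]1C=C1C(=O)[C@@](C)(CC=C(C)C)C(O)=C(C(=O)C(C)C)C1=O | intermediate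
32 | (6R)-3,5-dihydroxy-4-{[(1S,2R,5R)-2-hydroxy-2-methyl-5-(prop-1-en-2-yl)cyclopentyl]methyl}-6-methyl-6-(3-methylbut-2-en-1-yl)-2-(2-methylpropanoyl)cyclohexa-2,4-dien-1-one | C=C(C)[C@@H]1CC[C@@](C)(O)[C@H]1CC1=C(O)[C@@](C)(CC=C(C)C)C(=O)C(C(=O)C(C)C)=C1O | target

Total step count: 19. Longest linear sequence: 16 (steps 1 to 15, then step 19).

Steps most likely to fail

Step 11. The ring closure may stall through chelation of the catalyst by the carbonyl group. The vinyl ketone may also oligomerise, or the alkenes may migrate into conjugation. The fallback closes the same bond one oxidation level lower. It sets out from 19, which is reduced in the 1,2-sense (NaBH4, CeCl3·7H2O, MeOH, -78 °C) to (4R,5R)-4-{[tert-butyl(dimethyl)silyl]oxymethyl}-5-(prop-1-en-2-yl)hepta-1,6-dien-3-ol F1, obtained as both carbinol epimers. The electron-richer allylic alcohol is cyclised with the same ruthenium catalyst to (4R,5R)-5-{[tert-butyl(dimethyl)silyl]oxymethyl}-4-(prop-1-en-2-yl)cyclopent-2-en-1-ol F2. Allylic oxidation with MnO2 in CH2Cl2 erases the extra centre and comes back to the route at 20.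

Step 13. Facial selectivity may be poor because the isopropenyl group lies on the face that the methyl group must enter, or enolisation may compete. The fallback replaces steric control by hydroxyl direction.
- It sets out from 21, which is methylenated under non-basic conditions (Cp2TiMe2, toluene, 70 °C) to tert-butyl(dimethyl){[(1S,5R)-2-methylidene-5-(prop-1-en-2-yl)cyclopentyl]methoxy}silane F3.
- Bu4NF frees [(1S,5R)-2-methylidene-5-(prop-1-en-2-yl)cyclopentyl]methanol F4.
- Directed epoxidation (VO(acac)2, t-BuOOH, CH2Cl2, 0 °C) places oxygen on the face of the hydroxymethyl arm and gives [(3R,4R,5R)-5-(prop-1-en-2-yl)-1-oxaspiro[2.4]heptan-4-yl]methanol F5.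
- LiBHEt3 opens the epoxide at its CH2 terminus, and the sequence comes back to the route at 23.

Step 19. Retro-aldol opening or dehydration of the beta-hydroxy aldehyde under amine catalysis may outpace a slow condensation at the hindered formyl group. The fallback masks the carbinol during the coupling.
- It sets out from 23, which is bis-silylated (Et3SiOTf, 2,6-lutidine) to (1R,2R,3R)-1-methyl-3-(prop-1-en-2-yl)-1-(triethylsilyloxy)-2-(triethylsilyloxymethyl)cyclopentane F6.
- Swern conditions ((COCl)2, DMSO, Et3N, -78 to -30 °C) oxidise the primary silyl ether selectively to (1S,2R,5R)-2-methyl-5-(prop-1-en-2-yl)-2-(triethylsilyloxy)cyclopentane-1-carbaldehyde F7.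
- Reductive alkylation of 30 under the conditions of step 19 gives the O-triethylsilyl ether of 32 F8.
- HF·pyridine in THF at 0 °C removes the silyl group, and the sequence comes back to the route at 32.

Further compounds
F1 | step 11 | (4R,5R)-4-{[tert-butyl(dimethyl)silyl]oxymethyl}-5-(prop-1-en-2-yl)hepta-1,6-dien-3-ol (both C3 epimers) | C=CC(O)[C@@H](CO[Si](C)(C)C(C)(C)C)[C@@H](C=C)C(C)=C
F2 | step 11 | (4R,5R)-5-{[tert-butyl(dimethyl)silyl]oxymethyl}-4-(prop-1-en-2-yl)cyclopent-2-en-1-ol (both C1 epimers) | C=C(C)[C@@H]1C=CC(O)[C@H]1CO[Si](C)(C)C(C)(C)C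
F3 | step 13 | tert-butyl(dimethyl){[(1S,5R)-2-methylidene-5-(prop-1-en-2-yl)cyclopentyl]methoxy}silane | C=C(C)[C@@H]1CCC(=C)[C@H]1CO[Si](C)(C)C(C)(C)C
F4 | step 13 | [(1S,5R)-2-methylidene-5-(prop-1-en-2-yl)cyclopentyl]methanol | C=C(C)[C@@H]1CCC(=C)[C@H]1CO
F5 | step 13 | [(3R,4R,5R)-5-(prop-1-en-2-yl)-1-oxaspiro[2.4]heptan-4-yl]methanol | C=C(C)[C@@H]1CC[C@@]2(OC2)[C@H]1CO
F6 | step 19 | (1R,2R,3R)-1-methyl-3-(prop-1-en-2-yl)-1-(triethylsilyloxy)-2-(triethylsilyloxymethyl)cyclopentane | C=C(C)[C@@H]1CC[C@@](C)(O[Si](CC)(CC)CC)[C@H]1CO[Si](CC)(CC)CC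
F7 | step 19 | (1S,2R,5R)-2-methyl-5-(prop-1-en-2-yl)-2-(triethylsilyloxy)cyclopentane-1-carbaldehyde | C=C(C)[C@@H]1CC[C@@](C)(O[Si](CC)(CC)CC)[C@H]1C=O
F8 | step 19 | O-triethylsilyl ether of 32 at the cyclopentane carbinol | C=C(C)[C@@H]1CC[C@@](C)(O[Si](CC)(CC)CC)[C@H]1CC1=C(O)[C@@](C)(CC=C(C)C)C(=O)C(C(=O)C(C)C)=C1O
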